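Read the zeta run from its late end: at 40.0 min it shows 73% target and 16% starting material, so 11.0% of the charge stands in neither column, more than the scatter of a reading. The last eta readings, 26% and 74%, account for the whole charge at a partner charge of 0.28 M.

| flask | starting material | coupling partner | temperature | remark | time |
|---|---|---|---|---|---|
| eta | 1 M | 0.28 M | 45 °C | run made earlier |  |
| zeta | 1 M | 1.1 M | 70 °C | run made earlier |  |
| cedar | 1.0 M | 0.500 M | 90 °C |  | 2.5 h |
| alder | 1.0 M | 1.50 M | 50 °C |  | 2.5 h |

- eta (time / min: target / %, starting material / %): 25.0: 9, 90; 50.0: 15, 81; 80.0: 19, 78; 120: 26, 74
- zeta (time / min: target / %, starting material / %): 4.00: 37, 59; 15.0: 58, 29; 20.0: 65, 26; 40.0: 73, 16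

(standard deviation of a reading: 1.5 percentage points)

- a reading or a percentage of target counts all its forms, free or not

1. the flask that ends with the higher amount of target, in percent of the starting material charged, or "neither" when 2 percentage points or less lies between them (cedar / alder / neither)
2. final target, as a percentage of the starting material charged, in cedar
3. final target, as a percentage of the starting material charged, in alder

My reckoning: assume a side path whose rate, over the target rate, grows in proportion to c(coupling partner), and which spends two partner per starting material. In zeta, c(coupling partner) then falls from 1.1 M to 0.150 M, a mean of 0.625 M. This gives the reading s = 0.241 M⁻¹. Call s the partner penalty: material lost per target made, per molar of partner. The inverse of s·c is the selectivity factor at that moment. Carry s unchanged across temperature, which is an assumption.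

Bound alder by two extremes. Hold the partner at its charge, and the target share of converted material is one over one plus s·c, or 73.4%. Hold it at its end value of about 0.234 M, and the share is 94.7%. The partner falls during the run, so the ratio drifts toward target and the real share lies between; the mean partner gives 82.7%.

The first eta reading gives a chord k = 0.0129 M⁻¹ min⁻¹ at 45 °C, and the first zeta reading gives 0.0841 M⁻¹ min⁻¹ at 70 °C; both are rough readings. Interpolate ln k to alder's 50 °C, which gives 0.0187 M⁻¹ min⁻¹. The partner falls during alder, so a fixed time constant does not apply; use the integrated second-order law, counting one partner per starting material, and 9.79% stays unconverted. I expect 74.6% target in alder.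

Cedar has the coupling partner as limiting reagent. With the partner spent and its mean at half the charge, target is c/(one plus s·c), or 44.6%, so alder ends higher.

The forecast says alder, with 42% in cedar and 83% in alder, after “less side loss and slowing”.

The flasks give alder: 45.2% in cedar and 74.3% in alder.

    starting material + coupling partner → target (k = 0.0310 M⁻¹ min⁻¹, Ea = 66.0 kJ mol⁻¹)
    starting material + 2 coupling partner → side product (k = 0.00980 M⁻² min⁻¹, Ea = 57.0 kJ mol⁻¹)
    crystals ⇌ target, rate k3*(cs3 - [target]) while solid is left; crystals form when [target] > cs3 (solubility = 0.430 M, k = 1.30 min⁻¹)
    (constants at 50 °C)

Alder stops short mainly through the side path: without it the same flask ends at 96.5%, not 74.3%. Its partner falls to 23% of charge, so s at the mean partner gives 0.222 side product per target, against 0.277 in the flask. Cedar's neighbour with 0.85 M of partner ends with 0% of it, and c/(one plus s·c) gives 70.5%. That flask holds 72.3% target.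

The numbers in the tables are simulated on assumed constants, noise included.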